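## Structural features

Verbenachalcone (17) is a bis-dihydrochalcone of four benzene rings. Two 2,4-dihydroxyphenyl ketone rings (ring A and ring B) are each tied through a C(=O)–CH2–CH2 chain to ring C and to ring D, and rings C and D are joined by one diaryl ether oxygen. Ring C carries OMe at C1, the ether oxygen at the neighbouring C6 and its chain at C3 (meta to C1, para to C6). Ring D carries a free OH ortho to the ether oxygen and its chain para to that OH. There is no stereocentre, so no stereocentres stand next to each other; the only stereochemical element on the way is alkene geometry in intermediates, which is erased. The fragile groups are the five electron-rich phenols (oxidation, interference with bases and metal catalysts) and the two aryl ketones, which can be over-reduced at the benzylic carbonyl. The real difficulty is the unsymmetrical diaryl ether: the C–O–C bridge is flanked by an oxygen on each ring, so a direct aryl–oxygen coupling is hindered, and the two flanking oxygens (OMe on ring C, OH on ring D) must be told apart. The key step uses the O–C6–C1(O)–C2 segment of ring C, which is the O–CH2–C(=O)–CH3 unit of an aryloxyacetone, and the carbon substituent at C3, so that C3, C4 and C5 come from a three-carbon 1,3-dielectrophile. The ether oxygen is thus attached to an sp3 carbon by plain alkylation before ring C exists, and the C1 oxygen appears as the only free phenol.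

## Logic of the disconnections

17 to 16. The five phenolic O–H bonds are traced back to O–benzyl bonds and the two CH2–CH2 units of the arms to C=C bonds. One kind of protecting group then falls in the same operation that saturates the enones, and no free phenol is carried through the route. The forward step must stop before the aryl ketones are reduced.

16 to 13 and two molecules of 15. Both Cα=Cβ bonds of the enones are cut (aldol retron). The arms are identical, so one ketone used twice resolves the whole periphery and leaves a dialdehyde core. The forward step must take both aldehydes to completion, and the ketone partner must carry no free phenol that could close to a flavanone.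

15 to 14. The two O–benzyl bonds are cut, which leads to a common catalogue ketone. The forward step must also alkylate the hydrogen-bonded ortho hydroxyl.

13 to 12 to 11. No skeletal bond is cut; the two formyl groups are traced to hydroxymethyl groups and then to methyl esters. The annulation delivers the C3 substituent as a carboxylate, and going through the diol avoids an unreliable partial reduction of aromatic esters. The hydride must spare the benzyl, methyl and diaryl ethers, and the oxidant must stop at the aldehyde.

11 to 10. The O–CH3 bond on ring C is cut. In 10 this oxygen is the only free hydroxyl while the ring D oxygen is still benzylated, so the two flanking oxygens are differentiated by construction and methylation needs no selectivity.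

10 to 4 and 7. The bonds C5–C6 and C2–C3 of ring C are cut. Ring C disappears, and the hindered diaryl ether becomes an alkyl aryl ether of a methyl ketone, with a three-carbon enaminone supplying C3–C5 and the ester carbon. One step thus builds the ring, two C–C bonds and the 1,2,4-substitution pattern. The forward step requires that the first C–C bond is made by the aryloxy-bearing carbon of 4 at the β-carbon of 7.

4 to 2 and 3. The O–CH2 bond is cut, so the ether oxygen is introduced by SN2 alkylation of a phenol with an α-halo ketone. Only one phenol may be free at this stage.

2 to 1. The O–benzyl bond at the 4-oxygen is cut, which leads to a cheap catechol ester. The forward step must distinguish the two hydroxyls, and it relies on the higher acidity of the one para to the ester.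

7 to 5 and 6. The bond between the methyl carbon of the keto ester and the aminomethylene carbon is cut. Both pieces are commodity reagents, and the methyl ester matches the methanol released, so the ester cannot scramble.

## Other disconnections considered

Alternative 1: The cut is at the two aryl–CH2 bonds that join ring C and ring D to their arms. In the forward direction the dibromide 1-(benzyloxy)-4-bromo-2-(4-bromo-2-methoxyphenoxy)benzene A2 and two equivalents of the redox-active ester 1,3-dioxoisoindolin-2-yl 4-[2,4-bis(benzyloxy)phenyl]-4-oxobutanoate A3 would be coupled. The conditions are constant-current electrolysis with NiBr2 and a bipyridine ligand in an undivided cell with a zinc anode, and the product would be pentabenzyl verbenachalcone A1; hydrogenolysis would finish the synthesis.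
- In favour: both arms arrive complete and at the ketone oxidation level, so no ester-to-aldehyde adjustment and no enone are needed, and no C=C bond has to be reduced at the end.
- Against: A2 already contains the hindered, unsymmetrical diaryl ether, so the central problem is only moved to a copper-mediated ether coupling that must spare two aryl bromides. Bromination after ether formation would go para to the methoxy group of ring C, which is the wrong carbon. Both C–Br bonds sit para to oxygen donors on electron-rich rings, where oxidative addition to low-valent nickel is slow and radical dimerisation or hydrodehalogenation can compete, and the coupling must succeed twice.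
- Comparison: on structure, the alternative keeps ring C intact and the chosen plan builds it. On mechanism, it relies on radical capture at nickel where the chosen plan uses polar enolate chemistry. On step economy, the alternative is the better once a core is in hand (coupling and hydrogenolysis, against five steps from 10). Over the whole route the gain is likely to be lost in making A2 and A3.

Alternative 2: The cut is inside ring D, which is closed instead of ring C. The aryloxyacetone methyl 3-[3-methoxy-4-(2-oxopropoxy)phenyl]propanoate A5 would condense with the 2-substituted vinamidinium hexafluorophosphate A6 under KOtBu, with loss of two molecules of amine. The product would be the phenol methyl 3-[4-[2-hydroxy-5-(3-methoxy-3-oxopropyl)phenoxy]-3-methoxyphenyl]propanoate A4.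
- In favour: the vinamidinium is symmetrical, so either order of attack by the two α-carbons of A5 gives the same ring; on regiochemistry this alternative is better than the chosen plan. The methoxy group comes with the starting phenol, the ring D hydroxyl emerges free where the target wants it, and both three-carbon chains are in place, so A4 should be reached in fewer steps than 11.
- Against: A6 bears a plain alkyl substituent, and vinamidinium salts are most dependably made from aryl- or heteroatom-substituted acetic acids. The two propanoate esters must then become 2,4-dihydroxyphenyl ketones. A double Friedel–Crafts acylation of an unprotected ring A precursor competes with cyclisation of the 3-arylpropanoyl units to indanones, because ring C is activated para to its methoxy group at the carbon next to the chain. An amide and aryl-metal sequence with protection would add steps.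
- Comparison: the mechanism is of the same family as the chosen key step, closing by attack on an iminium carbon rather than by aldol addition to a keto ester. The alternative is equal or better up to the diaryl ether and weaker in the endgame, where the chosen plan has a Claisen–Schmidt condensation and one hydrogenation.

Alternative 3: The cut is at the ring–carbonyl and carbonyl–alkyne bonds of both arms. The diyne 1-(benzyloxy)-4-ethynyl-2-(4-ethynyl-2-methoxyphenoxy)benzene A8, carbon monoxide A10 and two equivalents of 2,4-bis(benzyloxy)-1-iodobenzene A9 would be joined under PdCl2(PPh3)2 and an amine base (carbonylative Sonogashira coupling). The product would be the pentabenzyl bis(ynone) A7, and one hydrogenation would then reduce both ynones and remove the benzyl groups.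
- In favour: four C–C bonds form in one operation, the carbonyl carbons come from A10, and the endgame from A7 is one step, equal to the chosen plan's step from 16.
- Against: A8 contains the finished diaryl ether, so the hard part is not addressed. A8 would have to come from a dialdehyde such as 13 by homologation or from A2 by alkynylation, which adds steps to a core the chosen route already reaches. A9 is an electron-rich, ortho-alkoxy aryl iodide, for which direct alkynylation without CO insertion and alkyne homocoupling are realistic competitors, and both ends must react. The reduction of A7 takes up more hydrogen and passes through the same enones, so the over-reduction risk is no smaller.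
- Comparison: on structure, it is an arm-attachment method and not a solution for the ether. On mechanism, it is a palladium acyl cycle against a base-mediated condensation. On step economy, it is equal at the last stage and longer overall, because 13 needs no further homologation in the chosen plan.

Key step: step 4

## Route

Step 1
Reactants: 1 methyl 3,4-dihydroxybenzoate
Product: 2 methyl 4-(benzyloxy)-3-hydroxybenzoate
Conditions: BnBr (1.0 equiv), K2CO3 (1.0 equiv), DMF, 0 °C → rt
Reagents that add atoms: benzyl bromide, BrCc1ccccc1
Why: Williamson ether synthesis; the hydroxyl para to the ester is the more acidic one, so one equivalent of a weak base should form and benzylate its phenoxide preferentially, and the dibenzyl ether and the 3-O isomer are removed by crystallisation or chromatography.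

Step 2
Reactants: 2 methyl 4-(benzyloxy)-3-hydroxybenzoate, 3 chloroacetone
Product: 4 methyl 4-(benzyloxy)-3-(2-oxopropoxy)benzoate
Conditions: K2CO3, KI (cat.), acetone, reflux
Reagents that add atoms: none
Why: SN2 O-alkylation of the only free phenol by an activated α-halo ketone (Williamson ether synthesis with Finkelstein catalysis by iodide); this makes the future diaryl ether C–O bond at an sp3 carbon.

Step 3
Reactants: 5 methyl pyruvate, 6 N,N-dimethylformamide dimethyl acetal
Product: 7 methyl (E)-4-(dimethylamino)-2-oxobut-3-enoate
Conditions: CH2Cl2, 0 °C → rt (6 added slowly, 1.0 equiv)
Reagents that add atoms: none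
Why: Aminomethylenation of the only enolisable carbon of the α-keto ester by the amide acetal; the push–pull enaminone should form as the E isomer, and the methyl ester matches the methanol released.

Step 4
Reactants: 4 methyl 4-(benzyloxy)-3-(2-oxopropoxy)benzoate, 7 methyl (E)-4-(dimethylamino)-2-oxobut-3-enoate
Product: 10 methyl 4-[2-(benzyloxy)-5-(methoxycarbonyl)phenoxy]-3-hydroxybenzoate, via open-chain enedione 8 (not isolated), via cyclic aldol adduct 9 (not isolated)
Conditions: NaOMe (2.5 equiv), MeOH–THF, 0 °C → 60 °C; then AcOH
Reagents that add atoms: none
Why: The closest known reaction type is the base-mediated [3+3] benzannulation of a ketone with a β-amino enone to a phenol; this pairing of an α-aryloxy methyl ketone with the enaminone of an α-keto ester has no direct precedent and rests on the following mechanism. Reversible enolisation by methoxide should favour the enolate at the aryloxy-substituted methylene of 4, which adds to the β-carbon of 7 and expels dimethylamine (vinylogous addition–elimination, new bond C5–C6) to give 8. The methyl ketone of 8 is then enolised and attacks the ketone carbonyl of the keto ester unit, which is strongly electrophilic and has no α-hydrogen of its own, in a 6-(enolendo)-exo-trig aldol closure (new bond C2–C3) that gives 9 once the C4=C5 bond has become cis through the extended enolate. Loss of water from 9 and tautomerisation of the cyclohexadienone should deliver the 3-hydroxy-4-aryloxybenzoate 10, and formation of its phenoxide makes the sequence irreversible. No stereocentre persists, because the sp3 centres of 8 and 9 are erased on aromatisation. The selectivity needed is that the aryloxy-bearing carbon, and not the methyl carbon, makes the first bond to the β-carbon; the inductive effect of the aryloxy group under equilibrating conditions should secure this, in line with the known preference of aryloxyacetones to condense with amide acetals at that methylene. The reverse order would lead to the 2-aryloxy-3-hydroxybenzoate isomer. Methoxide makes any ester exchange degenerate and leaves the benzyl ether and the ring D ester untouched.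

Step 5
Reactants: 10 methyl 4-[2-(benzyloxy)-5-(methoxycarbonyl)phenoxy]-3-hydroxybenzoate
Product: 11 methyl 4-[2-(benzyloxy)-5-(methoxycarbonyl)phenoxy]-3-methoxybenzoate
Conditions: MeI, K2CO3, DMF, rt
Reagents that add atoms: iodomethane, CI
Why: Williamson O-methylation of the only free phenol; the ring D oxygen is still benzylated, so the methoxy group is placed on ring C without any selectivity problem.

Step 6
Reactants: 11 methyl 4-[2-(benzyloxy)-5-(methoxycarbonyl)phenoxy]-3-methoxybenzoate
Product: 12 [4-(benzyloxy)-3-[4-(hydroxymethyl)-2-methoxyphenoxy]phenyl]methanol
Conditions: LiAlH4, THF, 0 °C → rt; then H2O, aq. NaOH (Fieser work-up)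
Reagents that add atoms: none
Why: Hydride reduction of both aromatic esters to benzylic alcohols; benzyl, methyl and diaryl ethers are inert to LiAlH4, and full reduction is chosen because partial reduction of aryl esters tends to over-reduce.

Step 7
Reactants: 12 [4-(benzyloxy)-3-[4-(hydroxymethyl)-2-methoxyphenoxy]phenyl]methanol
Product: 13 4-(benzyloxy)-3-(4-formyl-2-methoxyphenoxy)benzaldehyde
Conditions: MnO2 (activated, excess), CH2Cl2, rt
Reagents that add atoms: none
Why: Activated MnO2 oxidises benzylic alcohols selectively to aldehydes and does not go on to the acids.

Step 8
Reactants: 14 1-(2,4-dihydroxyphenyl)ethan-1-one (2',4'-dihydroxyacetophenone)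
Product: 15 1-[2,4-bis(benzyloxy)phenyl]ethan-1-one
Conditions: BnBr (2.4 equiv), K2CO3, KI (cat.), DMF, 80 °C
Reagents that add atoms: benzyl bromide, BrCc1ccccc1
Why: Double Williamson benzylation; heating in DMF should also alkylate the hydrogen-bonded ortho hydroxyl, and full protection prevents flavanone formation and phenoxide deactivation in the aldol step.

Step 9
Reactants: 13 4-(benzyloxy)-3-(4-formyl-2-methoxyphenoxy)benzaldehyde, 15 1-[2,4-bis(benzyloxy)phenyl]ethan-1-one (2.2 equiv)
Product: 16 (E)-3-[4-(benzyloxy)-3-[4-[(E)-3-[2,4-bis(benzyloxy)phenyl]-3-oxoprop-1-en-1-yl]-2-methoxyphenoxy]phenyl]-1-[2,4-bis(benzyloxy)phenyl]prop-2-en-1-one (the E,E bis-chalcone)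
Conditions: KOH (50 % aq.), EtOH–THF, rt
Reagents that add atoms: none
Why: Double Claisen–Schmidt condensation; the non-enolisable aldehydes accept the ketone enolate and E1cB dehydration gives the conjugated E-enones under thermodynamic control, the geometry being of no consequence because both alkenes are hydrogenated next.

Step 10
Reactants: 16 the E,E bis-chalcone
Product: 17 verbenachalcone, 3-[4-hydroxy-3-[4-[3-(2,4-dihydroxyphenyl)-3-oxopropyl]-2-methoxyphenoxy]phenyl]-1-(2,4-dihydroxyphenyl)propan-1-one
Conditions: H2 (1 atm), Pd/C (10 %), THF–MeOH, rt; stopped at the calculated uptake
Reagents that add atoms: none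
Why: Heterogeneous hydrogenation should saturate both enone C=C bonds and hydrogenolysis should cleave all five benzyl ethers in the same operation; the electron-rich aryl ketones, hydrogen-bonded to the ortho hydroxyl once that is unveiled, are reduced far more slowly.

## Compound list

1 | methyl 3,4-dihydroxybenzoate | COC(=O)c1ccc(O)c(O)c1 | starting material
2 | methyl 4-(benzyloxy)-3-hydroxybenzoate | COC(=O)c1ccc(OCc2ccccc2)c(O)c1 | intermediate
3 | chloroacetone | CC(=O)CCl | starting material
4 | methyl 4-(benzyloxy)-3-(2-oxopropoxy)benzoate | COC(=O)c1ccc(OCc2ccccc2)c(OCC(C)=O)c1 | intermediate
5 | methyl pyruvate | COC(=O)C(C)=O | starting material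
6 | N,N-dimethylformamide dimethyl acetal | COC(OC)N(C)C | starting material
7 | methyl (E)-4-(dimethylamino)-2-oxobut-3-enoate | COC(=O)C(=O)/C=C/N(C)C | intermediate
8 | methyl (E)-5-[2-(benzyloxy)-5-(methoxycarbonyl)phenoxy]-2,6-dioxohept-3-enoate (racemic, open-chain enedione, not isolated) | COC(=O)C(=O)/C=C/C(Oc1cc(C(=O)OC)ccc1OCc1ccccc1)C(C)=O | intermediate
9 | methyl 4-[2-(benzyloxy)-5-(methoxycarbonyl)phenoxy]-1-hydroxy-5-oxocyclohex-2-ene-1-carboxylate (mixture of racemic diastereomers, cyclic aldol adduct, not isolated) | COC(=O)C1(O)CC(=O)C(Oc2cc(C(=O)OC)ccc2OCc2ccccc2)C=C1 | intermediate
10 | methyl 4-[2-(benzyloxy)-5-(methoxycarbonyl)phenoxy]-3-hydroxybenzoate | COC(=O)c1ccc(Oc2cc(C(=O)OC)ccc2OCc2ccccc2)c(O)c1 | intermediate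
11 | methyl 4-[2-(benzyloxy)-5-(methoxycarbonyl)phenoxy]-3-methoxybenzoate | COC(=O)c1ccc(Oc2cc(C(=O)OC)ccc2OCc2ccccc2)c(OC)c1 | intermediate
12 | [4-(benzyloxy)-3-[4-(hydroxymethyl)-2-methoxyphenoxy]phenyl]methanol | COc1cc(CO)ccc1Oc1cc(CO)ccc1OCc1ccccc1 | intermediate
13 | 4-(benzyloxy)-3-(4-formyl-2-methoxyphenoxy)benzaldehyde | COc1cc(C=O)ccc1Oc1cc(C=O)ccc1OCc1ccccc1 | intermediate
14 | 1-(2,4-dihydroxyphenyl)ethan-1-one | CC(=O)c1ccc(O)cc1O | starting material
15 | 1-[2,4-bis(benzyloxy)phenyl]ethan-1-one | CC(=O)c1ccc(OCc2ccccc2)cc1OCc1ccccc1 | intermediate
16 | (E)-3-[4-(benzyloxy)-3-[4-[(E)-3-[2,4-bis(benzyloxy)phenyl]-3-oxoprop-1-en-1-yl]-2-methoxyphenoxy]phenyl]-1-[2,4-bis(benzyloxy)phenyl]prop-2-en-1-one | COc1cc(/C=C/C(=O)c2ccc(OCc3ccccc3)cc2OCc2ccccc2)ccc1Oc1cc(/C=C/C(=O)c2ccc(OCc3ccccc3)cc2OCc2ccccc2)ccc1OCc1ccccc1 | intermediate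
17 | verbenachalcone | COc1cc(CCC(=O)c2ccc(O)cc2O)ccc1Oc1cc(CCC(=O)c2ccc(O)cc2O)ccc1O | target

## Step count and least certain steps

Total step count: 10 steps. Longest linear sequence: 8 steps (steps 1, 2, 4, 5, 6, 7, 9 and 10, from 1 to 17); steps 3 and 8 prepare the side partners 7 and 15.

Step 4 (key step).
- Risk: loss of regiocontrol in the first C–C bond formation. This could happen by attack of the methyl-derived enolate on the β-carbon, or by 1,2-addition of the aryloxy enolate to the keto carbonyl followed by dehydration. Either path feeds the isomeric 2-aryloxy-3-hydroxybenzoate series. Stalling at the open-chain stage and base-induced self-condensation of the enaminone are also possible.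
- Fallback: give up ring construction and make the aryl–oxygen bond directly. Setting out from 2, an Ullmann-type coupling with commercial methyl 4-bromo-3-methoxybenzoate F1 (CuI, N,N-dimethylglycine, Cs2CO3, dioxane, about 100 °C) should give 11, where the route is rejoined before step 6. The bromide is activated by its para ester; the price is a coupling between two ortho-oxygenated partners.

Step 10.
- Risk: over-reduction of the aryl ketones to benzylic alcohols or methylene groups while the last benzyl ethers are still being cleaved, or the opposite, incomplete hydrogenolysis when the reaction is stopped early.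
- Fallback: separate the two tasks. Setting out from 16, homogeneous hydrogenation with RhCl(PPh3)3 under H2 should reduce only the enone C=C bonds and give pentabenzyl verbenachalcone F2. The benzyl ethers are then removed without any reductant by BCl3 and pentamethylbenzene in CH2Cl2 at −78 °C, which should spare the aryl methyl ether and the ketones, and the route ends at 17.

Step 3.
- Risk: self-aldol condensation of methyl pyruvate under the basic acetal, or a second aminomethylenation, which would erode the supply of 7.
- Fallback: replace the enaminone by the analogous β-alkoxy enone. Methyl (E)-4-ethoxy-2-oxobut-3-enoate F3, prepared by acylation of ethyl vinyl ether with methyl chlorooxoacetate in the presence of pyridine, is condensed with 4 under the conditions of step 4. Ethoxide is then the leaving group in place of dimethylamine; this variant sets out from 4 and returns to the route at 10.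

Step 1.
- Risk: incomplete discrimination between the two catechol hydroxyls, with dibenzylation and 3-O-benzylation lowering the throughput of 2.
- Fallback: reverse the order of the two alkylations and change the source of selectivity. Setting out from 1, the dianion (NaH, 2.1 equiv, DMSO) should react with one equivalent of 3 at the more nucleophilic, non-conjugated 3-phenoxide to give methyl 4-hydroxy-3-(2-oxopropoxy)benzoate F4. Benzylation of its remaining hydroxyl (BnBr, K2CO3, DMF) gives 4, where the route is rejoined.

## Further compounds

F1 | step 4 | methyl 4-bromo-3-methoxybenzoate | COC(=O)c1ccc(Br)c(OC)c1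
F2 | step 10 | pentabenzyl verbenachalcone, 3-[4-(benzyloxy)-3-[4-[3-[2,4-bis(benzyloxy)phenyl]-3-oxopropyl]-2-methoxyphenoxy]phenyl]-1-[2,4-bis(benzyloxy)phenyl]propan-1-one | COc1cc(CCC(=O)c2ccc(OCc3ccccc3)cc2OCc2ccccc2)ccc1Oc1cc(CCC(=O)c2ccc(OCc3ccccc3)cc2OCc2ccccc2)ccc1OCc1ccccc1
F3 | step 3 | methyl (E)-4-ethoxy-2-oxobut-3-enoate | CCO/C=C/C(=O)C(=O)OC
F4 | step 1 | methyl 4-hydroxy-3-(2-oxopropoxy)benzoate | COC(=O)c1ccc(O)c(OCC(C)=O)c1
A1 | alternative 1 | pentabenzyl verbenachalcone | COc1cc(CCC(=O)c2ccc(OCc3ccccc3)cc2OCc2ccccc2)ccc1Oc1cc(CCC(=O)c2ccc(OCc3ccccc3)cc2OCc2ccccc2)ccc1OCc1ccccc1
A2 | alternative 1 | 1-(benzyloxy)-4-bromo-2-(4-bromo-2-methoxyphenoxy)benzene | COc1cc(Br)ccc1Oc1cc(Br)ccc1OCc1ccccc1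
A3 | alternative 1 | 1,3-dioxoisoindolin-2-yl 4-[2,4-bis(benzyloxy)phenyl]-4-oxobutanoate | O=C(CCC(=O)c1ccc(OCc2ccccc2)cc1OCc1ccccc1)ON1C(=O)c2ccccc2C1=O
A4 | alternative 2 | methyl 3-[4-[2-hydroxy-5-(3-methoxy-3-oxopropyl)phenoxy]-3-methoxyphenyl]propanoate | COC(=O)CCc1ccc(Oc2cc(CCC(=O)OC)ccc2O)c(OC)c1
A5 | alternative 2 | methyl 3-[3-methoxy-4-(2-oxopropoxy)phenyl]propanoate | COC(=O)CCc1ccc(OCC(C)=O)c(OC)c1
A6 | alternative 2 | N-[(E)-3-(dimethylamino)-2-(3-methoxy-3-oxopropyl)prop-2-en-1-ylidene]-N-methylmethanaminium hexafluorophosphate | COC(=O)CC/C(C=[N+](C)C)=C\N(C)C.F[P-](F)(F)(F)(F)F
A7 | alternative 3 | pentabenzyl bis(ynone) analogue of verbenachalcone | COc1cc(C#CC(=O)c2ccc(OCc3ccccc3)cc2OCc2ccccc2)ccc1Oc1cc(C#CC(=O)c2ccc(OCc3ccccc3)cc2OCc2ccccc2)ccc1OCc1ccccc1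
A8 | alternative 3 | 1-(benzyloxy)-4-ethynyl-2-(4-ethynyl-2-methoxyphenoxy)benzene | COc1cc(C#C)ccc1Oc1cc(C#C)ccc1OCc1ccccc1
A9 | alternative 3 | 2,4-bis(benzyloxy)-1-iodobenzene | Ic1ccc(OCc2ccccc2)cc1OCc1ccccc1
A10 | alternative 3 | carbon monoxide | [C-]#[O+]
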